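**Retrosynthetic overview**
1. The target is the epicatechin-(4β→8) tetramer named in the task. The last C–C bond, C4(top unit)–C8, comes from Lewis acid ionisation of a 4-alkoxyflavan (23) and Friedel–Crafts capture by the epicatechin trimer 8, which is assembled from (−)-epicatechin by two iterative 4β→8 couplings; ester methanolysis and hydrogenolysis of sixteen benzyl ethers finish the route.
2. Ring C of the top unit is built de novo in one step by an auxiliary-controlled cationic [4+2] (oxa-Povarov) reaction of an O-aryl oxocarbenium ion (from mixed acetal 20, made of 3,5-bis(benzyloxy)phenol and 3,4-bis(benzyloxy)benzaldehyde) with the (Z)-2-alkoxyvinyl benzoate 15; it forms C2–C3 and C4–C4a and sets C2 and C3.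
3. Enabling feature: in the top flavan, O1–C8a=C4a of the phloroglucinol ring A together with the benzylic C2 is a latent cationic 2-oxadiene, and C3–C4 is a vicinally oxygenated two-carbon unit whose C4 substituent must in any case be a nucleofuge for the interflavan bond. The chiral auxiliary is therefore placed on the C4 oxygen and leaves in the coupling step.
4. Ring order: all aromatic rings are bought or arrive in epicatechin; ring C of the top unit is the only ring formed (step 11); the three lower rings C come intact from the chiral pool.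

Key step: step 11

Assumption: the sense of induction in step 11 follows the s-trans enol ether model given there (both enantiomers of trans-2-phenylcyclohexanol are sold, so the antipode would serve if the sense proved opposite). C4 of 23 is drawn as the all-cis (endo) epimer; this centre is ionised in step 12, so its configuration does not matter.

Step 1
Reactants: 1 (−)-epicatechin
Product: 2 5,7,3',4'-tetra-O-benzyl-(−)-epicatechin
Conditions: BnBr (4.4 equiv), K2CO3, DMF, 0 °C → rt, argon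
Reagents that add atoms: benzyl bromide, BrCc1ccccc1
Why: Williamson O-alkylation of the four phenols, which are far more acidic than the C3 alcohol; no stereocentre is involved.

Step 2
Reactants: 2 5,7,3',4'-tetra-O-benzyl-(−)-epicatechin
Product: 3 (2R,3R,4S)-5,7,3',4'-tetra-O-benzyl-4-(2-ethoxyethoxy)flavan-3-ol (4β, 3,4-trans)
Conditions: DDQ (2 equiv), 2-ethoxyethanol, CH2Cl2, rt
Reagents that add atoms: 2-ethoxyethanol, CCOCCO
Why: DDQ abstracts hydride from the benzylic C4 next to the electron-rich ring A, and the alcohol captures the cation anti to the C3 hydroxyl (oxidative benzylic alkoxylation), which sets C4 as 4β.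

Step 3
Reactants: 3 (2R,3R,4S)-5,7,3',4'-tetra-O-benzyl-4-(2-ethoxyethoxy)flavan-3-ol
Product: 4 (2R,3R,4S)-5,7,3',4'-tetra-O-benzyl-4-(2-ethoxyethoxy)flavan-3-yl acetate
Conditions: Ac2O, pyridine, cat. DMAP, rt
Reagents that add atoms: acetic anhydride, CC(=O)OC(C)=O
Why: DMAP-catalysed acylation of the secondary alcohol; the acetate later shields the C3 face and blocks O-alkylation.

Step 4
Reactants: 4 (2R,3R,4S)-5,7,3',4'-tetra-O-benzyl-4-(2-ethoxyethoxy)flavan-3-yl acetate; 2 5,7,3',4'-tetra-O-benzyl-(−)-epicatechin (4 equiv)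
Product: 6 [3-O-acetyl-5,7,3',4'-tetra-O-benzylepicatechin]-(4β→8)-[5,7,3',4'-tetra-O-benzylepicatechin], via flavan-4-yl cation triflate 5 (not isolated)
Conditions: TMSOTf (cat.), CH2Cl2, −78 °C; aq. NaHCO3
Reagents that add atoms: none
Why: Lewis acid ionisation of the C4 ether and Friedel–Crafts capture by C8 of the excess nucleophile anti to the C3 acetoxy group gives the 4β→8 bond (flavan-4-yl cation coupling), the excess of 2 holding back higher oligomers.

Step 5
Reactants: 6 [3-O-acetyl-5,7,3',4'-tetra-O-benzylepicatechin]-(4β→8)-[5,7,3',4'-tetra-O-benzylepicatechin] (1.2 equiv); 4 (2R,3R,4S)-5,7,3',4'-tetra-O-benzyl-4-(2-ethoxyethoxy)flavan-3-yl acetate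
Product: 8 [3-O-acetyl-5,7,3',4'-tetra-O-benzylepicatechin]-(4β→8)-[3-O-acetyl-5,7,3',4'-tetra-O-benzylepicatechin]-(4β→8)-[5,7,3',4'-tetra-O-benzylepicatechin], via flavan-4-yl cation tetrafluoroborate 7 (not isolated)
Conditions: AgBF4 (silver tetrafluoroborate, 0.2 equiv), 4 Å MS, CH2Cl2, −20 → 0 °C, dark; aq. NaHCO3
Reagents that add atoms: none
Why: The monovalent silver Lewis acid ionises the C4 ether to the ring-A-stabilised cation as its tetrafluoroborate, which allows a near-equimolar flavan-4-yl cation Friedel–Crafts coupling with the valuable dimer; the only unsubstituted C8 of dimer 6 (upper unit) is the nucleophile and attack again occurs anti to the C3 acetoxy group (4β), the proton released returning the alkoxide as 2-ethoxyethanol and the silver salt to the cycle.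

Step 6
Reactants: 9 (1S,2R)-trans-2-phenylcyclohexanol
Product: 11 allyl (1S,2R)-2-phenylcyclohexyl ether, via sodium alkoxide 10 (not isolated)
Conditions: NaH, DMF, 0 °C; allyl bromide, 0 °C → rt
Reagents that add atoms: allyl bromide, C=CCBr
Why: Williamson etherification of the alkoxide with an allylic halide; the carbinol stereocentre is not touched.

Step 7
Reactants: 11 allyl (1S,2R)-2-phenylcyclohexyl ether
Product: 13 2-{[(1S,2R)-2-phenylcyclohexyl]oxy}acetaldehyde, via secondary ozonide 12 (not isolated)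
Conditions: O3, CH2Cl2, −78 °C (indicator dye); PPh3, −78 °C → rt
Reagents that add atoms: ozone, [O-][O+]=O
Why: Ozonolysis of the terminal alkene with reductive work-up gives the α-alkoxy aldehyde, the phenyl ring being far less reactive towards ozone at −78 °C.

Step 8
Reactants: 13 2-{[(1S,2R)-2-phenylcyclohexyl]oxy}acetaldehyde
Product: 15 (Z)-2-{[(1S,2R)-2-phenylcyclohexyl]oxy}ethenyl benzoate, via potassium Z-enolate 14 (not isolated)
Conditions: t-BuOK, THF, −78 °C (aldehyde added to base); BzCl, −78 → 0 °C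
Reagents that add atoms: benzoyl chloride, O=C(Cl)c1ccccc1
Why: O-acylation of the aldehyde enolate, whose Z geometry is fixed by potassium chelation between the enolate oxygen and the α-alkoxy oxygen (enol ester formation).

Step 9
Reactants: 16 3,4-bis(benzyloxy)benzaldehyde
Product: 17 3,4-bis(benzyloxy)benzaldehyde dimethyl acetal
Conditions: HC(OMe)3 (3 equiv), cat. p-TsOH, CH2Cl2, rt; Et3N quench
Reagents that add atoms: trimethyl orthoformate, COC(OC)OC
Why: Acid-catalysed acetalisation with the orthoformate as methoxy donor and water scavenger.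

Step 10
Reactants: 17 3,4-bis(benzyloxy)benzaldehyde dimethyl acetal; 18 3,5-bis(benzyloxy)phenol
Product: 20 1,3-bis(benzyloxy)-5-{[3,4-bis(benzyloxy)phenyl](methoxy)methoxy}benzene (racemic at the acetal carbon), via α-chlorobenzyl methyl ether 19 (not isolated)
Conditions: AcCl (1.05 equiv), CH2Cl2, 0 °C → rt; then 18, i-Pr2NEt, CH2Cl2, −20 °C → rt; base-washed silica
Reagents that add atoms: none
Why: Acetal–acyl chloride exchange gives the α-chloro ether, a hard electrophile that O-alkylates the phenol under amine base as in MOM ether formation; the acetal stereocentre is erased in step 11.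

Step 11
Reactants: 20 1,3-bis(benzyloxy)-5-{[3,4-bis(benzyloxy)phenyl](methoxy)methoxy}benzene; 15 (Z)-2-{[(1S,2R)-2-phenylcyclohexyl]oxy}ethenyl benzoate (1.5 equiv)
Product: 23 (2R,3R,4R)-5,7-bis(benzyloxy)-2-[3,4-bis(benzyloxy)phenyl]-4-{[(1S,2R)-2-phenylcyclohexyl]oxy}chroman-3-yl benzoate, via O-aryl oxocarbenium triflate 21 (not isolated), via C4 alkoxycarbenium triflate 22 (not isolated)
Conditions: 2,6-di-tert-butyl-4-methylpyridine (DTBMP, 1.2 equiv), 4 Å MS, CH2Cl2, −78 °C; TMSOTf (1.05 equiv) added slowly; Et3N then aq. NaHCO3 at −78 °C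
Reagents that add atoms: none
Why: Proposed new method: TMSOTf silylates the more basic methoxy oxygen of 20 and MeOTMS leaves, giving the E-configured O-aryl oxocarbenium ion 21, a cationic 2-oxadiene (C2=O1–C8a=C4a); its C2 is attacked by the benzoyloxy-bearing carbon of 15 (C2–C3 bond; the alkoxy group is the stronger donor, so the charge moves to C4 as alkoxycarbenium ion 22), and ring A then alkylates C4 (C4–C4a bond) with loss of a proton to DTBMP. The closest known reactions are the oxa-Povarov reaction of O-aryl oxocarbenium ions with styrenes and cycloalkenes, the Povarov reaction of N-aryl iminium ions with enol ethers, and Lewis-acid-promoted inverse-demand [4+2] cycloadditions of chiral 2-acyloxyvinyl ethers; a 1,2-dioxygenated alkene and auxiliary control have not been shown in the oxa series. Ring C closes by 6-exo-trig Friedel–Crafts attack of C4a on the C4=O+ bond, the whole being a formal [4+2] cycloaddition. C2 and C3 are set in the first bond formation: both oxygen substituents of the Z-alkene lie endo to the oxadiene and the ring B aryl group of E-configured 21 points outward, which gives the 2,3-cis relation, and the absolute sense comes from the auxiliary, because the Z-enol ether reacts through its s-trans conformer, in which the phenyl group of the (1S,2R)-cyclohexyl ring covers the Re face of C3, so that C2 bonds to the Si face (3R, hence 2R); C4 is expected cis but is erased later. The step needs regioselectivity in the alkene (alkoxy versus acyloxy donor strength), the correct direction of acetal ionisation (methoxy is the more basic oxygen and the aryloxy cation is strongly stabilised by the 3,4-dialkoxyphenyl group), no choice of ring-closure site (the two ortho positions of the symmetrical 3,5-bis(benzyloxy)phenoxy ring are equivalent) and survival of the ionisable C4 ether of 23 (TMSOTf is used stoichiometrically with DTBMP and is spent as MeOTMS and pyridinium triflate).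

Step 12
Reactants: 23 (2R,3R,4R)-5,7-bis(benzyloxy)-2-[3,4-bis(benzyloxy)phenyl]-4-{[(1S,2R)-2-phenylcyclohexyl]oxy}chroman-3-yl benzoate; 8 trimer (1.5 equiv, excess recovered)
Product: 25 [3-O-benzoyl-5,7,3',4'-tetra-O-benzylepicatechin]-(4β→8)-[3-O-acetyl-5,7,3',4'-tetra-O-benzylepicatechin]-(4β→8)-[3-O-acetyl-5,7,3',4'-tetra-O-benzylepicatechin]-(4β→8)-[5,7,3',4'-tetra-O-benzylepicatechin], via 3-O-benzoyl flavan-4-yl cation triflate 24 (not isolated)
Conditions: TMSOTf (cat.), CH2Cl2, −78 → −40 °C, 23 added slowly to 8; aq. NaHCO3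
Reagents that add atoms: none
Why: Ionisation of the C4 auxiliary ether gives the ring A-stabilised cation, which the free C8 of the upper unit of 8 attacks anti to the participating C3 benzoate (flavan-4-yl cation Friedel–Crafts coupling), setting C4 as 4β and releasing the auxiliary alcohol.

Step 13
Reactants: 25 protected tetramer (one benzoate, two acetates)
Product: 26 hexadeca-O-benzyl epicatechin-(4β→8) tetramer (5,7,3',4'-tetra-O-benzyl on each of the four units, four free C3 hydroxyls)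
Conditions: NaOMe, MeOH/THF 1:1, 40 °C
Reagents that add atoms: none
Why: Zemplén-type transesterification removes the benzoate and both acetates, while benzyl ethers and interflavan bonds are inert to methoxide and no stereocentre is touched.

Step 14
Reactants: 26 hexadeca-O-benzyl epicatechin-(4β→8) tetramer
Product: 27 epicatechin-(4β→8)-epicatechin-(4β→8)-epicatechin-(4β→8)-epicatechin (the target tetramer)
Conditions: H2 (1 atm), Pd(OH)2/C, THF/MeOH/H2O, rt; filtration, Sephadex LH-20, lyophilisation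
Reagents that add atoms: none
Why: Hydrogenolysis of the sixteen benzyl aryl ethers under neutral conditions, which is expected to leave the benzylic C–O and C–C bonds of the flavan rings intact, as is usual for benzylated procyanidins.

**Compound list**
1 | (−)-epicatechin | Oc1cc(O)c2c(c1)O[C@H](c1ccc(O)c(O)c1)[C@H](O)C2 | starting material
2 | 5,7,3',4'-tetra-O-benzyl-(−)-epicatechin | c3ccccc3COc1cc(OCc3ccccc3)c2c(c1)O[C@H](c1ccc(OCc3ccccc3)c(OCc3ccccc3)c1)[C@H](O)C2 | intermediate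
3 | (2R,3R,4S)-5,7,3',4'-tetra-O-benzyl-4-(2-ethoxyethoxy)flavan-3-ol | c3ccccc3COc1cc(OCc3ccccc3)c2c(c1)O[C@H](c1ccc(OCc3ccccc3)c(OCc3ccccc3)c1)[C@H](O)[C@H]2OCCOCC | intermediate
4 | (2R,3R,4S)-5,7,3',4'-tetra-O-benzyl-4-(2-ethoxyethoxy)flavan-3-yl acetate | c3ccccc3COc1cc(OCc3ccccc3)c2c(c1)O[C@H](c1ccc(OCc3ccccc3)c(OCc3ccccc3)c1)[C@H](OC(C)=O)[C@H]2OCCOCC | intermediate
5 | 3-O-acetyl-5,7,3',4'-tetra-O-benzylepicatechin-4-yl cation triflate | c3ccccc3COc1cc(OCc3ccccc3)c2c(c1)O[C@H](c1ccc(OCc3ccccc3)c(OCc3ccccc3)c1)[C@H](OC(C)=O)[CH+]2.[O-]S(=O)(=O)C(F)(F)F | intermediate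
6 | [3-O-acetyl-tetra-O-benzylepicatechin]-(4β→8)-[tetra-O-benzylepicatechin] | c3ccccc3COc1cc(OCc3ccccc3)c2c(c1)O[C@H](c1ccc(OCc3ccccc3)c(OCc3ccccc3)c1)[C@H](OC(C)=O)[C@H]2c1c(OCc3ccccc3)cc(OCc3ccccc3)c2c1O[C@H](c1ccc(OCc3ccccc3)c(OCc3ccccc3)c1)[C@H](O)C2 | intermediate
7 | 3-O-acetyl-5,7,3',4'-tetra-O-benzylepicatechin-4-yl cation tetrafluoroborate | c3ccccc3COc1cc(OCc3ccccc3)c2c(c1)O[C@H](c1ccc(OCc3ccccc3)c(OCc3ccccc3)c1)[C@H](OC(C)=O)[CH+]2.F[B-](F)(F)F | intermediate
8 | [3-O-acetyl-tetra-O-benzylepicatechin]-(4β→8)-[3-O-acetyl-tetra-O-benzylepicatechin]-(4β→8)-[tetra-O-benzylepicatechin] | c3ccccc3COc1cc(OCc3ccccc3)c2c(c1)O[C@H](c1ccc(OCc3ccccc3)c(OCc3ccccc3)c1)[C@H](OC(C)=O)[C@H]2c1c(OCc3ccccc3)cc(OCc3ccccc3)c2c1O[C@H](c1ccc(OCc3ccccc3)c(OCc3ccccc3)c1)[C@H](OC(C)=O)[C@H]2c1c(OCc3ccccc3)cc(OCc3ccccc3)c2c1O[C@H](c1ccc(OCc3ccccc3)c(OCc3ccccc3)c1)[C@H](O)C2 | intermediate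
9 | (1S,2R)-trans-2-phenylcyclohexanol | O[C@H]1CCCC[C@@H]1c1ccccc1 | starting material
10 | sodium (1S,2R)-2-phenylcyclohexanolate | [Na+].[O-][C@H]1CCCC[C@@H]1c1ccccc1 | intermediate
11 | allyl (1S,2R)-2-phenylcyclohexyl ether | C=CCO[C@H]1CCCC[C@@H]1c1ccccc1 | intermediate
12 | 3-({[(1S,2R)-2-phenylcyclohexyl]oxy}methyl)-1,2,4-trioxolane (secondary ozonide, epimer mixture at the ring carbon) | C1OC(CO[C@H]2CCCC[C@@H]2c2ccccc2)OO1 | intermediate
13 | 2-{[(1S,2R)-2-phenylcyclohexyl]oxy}acetaldehyde | O=CCO[C@H]1CCCC[C@@H]1c1ccccc1 | intermediate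
14 | potassium (Z)-2-{[(1S,2R)-2-phenylcyclohexyl]oxy}ethenolate | [K+].[O-]/C=C\O[C@H]1CCCC[C@@H]1c1ccccc1 | intermediate
15 | (Z)-2-{[(1S,2R)-2-phenylcyclohexyl]oxy}ethenyl benzoate | O=C(O/C=C\O[C@H]1CCCC[C@@H]1c1ccccc1)c1ccccc1 | intermediate
16 | 3,4-bis(benzyloxy)benzaldehyde | O=Cc1ccc(OCc2ccccc2)c(OCc2ccccc2)c1 | starting material
17 | 3,4-bis(benzyloxy)benzaldehyde dimethyl acetal | COC(OC)c1ccc(OCc2ccccc2)c(OCc2ccccc2)c1 | intermediate
18 | 3,5-bis(benzyloxy)phenol | Oc1cc(OCc2ccccc2)cc(OCc2ccccc2)c1 | starting material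
19 | 1,2-bis(benzyloxy)-4-[chloro(methoxy)methyl]benzene (α-chloro ether, racemic) | COC(Cl)c1ccc(OCc2ccccc2)c(OCc2ccccc2)c1 | intermediate
20 | 1,3-bis(benzyloxy)-5-{[3,4-bis(benzyloxy)phenyl](methoxy)methoxy}benzene (racemic mixed acetal) | COC(Oc1cc(OCc2ccccc2)cc(OCc2ccccc2)c1)c1ccc(OCc2ccccc2)c(OCc2ccccc2)c1 | intermediate
21 | [3,4-bis(benzyloxy)benzylidene][3,5-bis(benzyloxy)phenyl]oxonium triflate (O-aryl oxocarbenium ion) | c3ccccc3COc1cc(OCc3ccccc3)cc(c1)[O+]=Cc1ccc(OCc3ccccc3)c(OCc3ccccc3)c1.[O-]S(=O)(=O)C(F)(F)F | intermediate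
22 | open-chain C4 alkoxycarbenium triflate after C2–C3 bond formation, (2R,3S), O-(1S,2R)-2-phenylcyclohexyl | c3ccccc3COc1cc(OCc3ccccc3)cc(c1)O[C@H](c1ccc(OCc3ccccc3)c(OCc3ccccc3)c1)[C@H](OC(=O)c1ccccc1)C=[O+][C@H]1CCCC[C@@H]1c1ccccc1.[O-]S(=O)(=O)C(F)(F)F | intermediate
23 | (2R,3R,4R)-5,7-bis(benzyloxy)-2-[3,4-bis(benzyloxy)phenyl]-4-{[(1S,2R)-2-phenylcyclohexyl]oxy}chroman-3-yl benzoate (2,3-cis, 3,4-cis) | c3ccccc3COc1cc(OCc3ccccc3)c2c(c1)O[C@H](c1ccc(OCc3ccccc3)c(OCc3ccccc3)c1)[C@H](OC(=O)c1ccccc1)[C@@H]2O[C@H]1CCCC[C@@H]1c1ccccc1 | intermediate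
24 | 3-O-benzoyl-5,7,3',4'-tetra-O-benzylepicatechin-4-yl cation triflate | c3ccccc3COc1cc(OCc3ccccc3)c2c(c1)O[C@H](c1ccc(OCc3ccccc3)c(OCc3ccccc3)c1)[C@H](OC(=O)c1ccccc1)[CH+]2.[O-]S(=O)(=O)C(F)(F)F | intermediate
25 | [3-O-benzoyl-tetra-O-benzylepicatechin]-(4β→8)-[3-O-acetyl-tetra-O-benzylepicatechin]-(4β→8)-[3-O-acetyl-tetra-O-benzylepicatechin]-(4β→8)-[tetra-O-benzylepicatechin] | c3ccccc3COc1cc(OCc3ccccc3)c2c(c1)O[C@H](c1ccc(OCc3ccccc3)c(OCc3ccccc3)c1)[C@H](OC(=O)c1ccccc1)[C@H]2c1c(OCc3ccccc3)cc(OCc3ccccc3)c2c1O[C@H](c1ccc(OCc3ccccc3)c(OCc3ccccc3)c1)[C@H](OC(C)=O)[C@H]2c1c(OCc3ccccc3)cc(OCc3ccccc3)c2c1O[C@H](c1ccc(OCc3ccccc3)c(OCc3ccccc3)c1)[C@H](OC(C)=O)[C@H]2c1c(OCc3ccccc3)cc(OCc3ccccc3)c2c1O[C@H](c1ccc(OCc3ccccc3)c(OCc3ccccc3)c1)[C@H](O)C2 | intermediate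
26 | hexadeca-O-benzyl epicatechin-(4β→8) tetramer | c3ccccc3COc1cc(OCc3ccccc3)c2c(c1)O[C@H](c1ccc(OCc3ccccc3)c(OCc3ccccc3)c1)[C@H](O)[C@H]2c1c(OCc3ccccc3)cc(OCc3ccccc3)c2c1O[C@H](c1ccc(OCc3ccccc3)c(OCc3ccccc3)c1)[C@H](O)[C@H]2c1c(OCc3ccccc3)cc(OCc3ccccc3)c2c1O[C@H](c1ccc(OCc3ccccc3)c(OCc3ccccc3)c1)[C@H](O)[C@H]2c1c(OCc3ccccc3)cc(OCc3ccccc3)c2c1O[C@H](c1ccc(OCc3ccccc3)c(OCc3ccccc3)c1)[C@H](O)C2 | intermediate
27 | epicatechin-(4β→8)-epicatechin-(4β→8)-epicatechin-(4β→8)-epicatechin (the cinnamtannin tetramer named in the task) | Oc1cc(O)c2c(c1)O[C@H](c1ccc(O)c(O)c1)[C@H](O)[C@H]2c1c(O)cc(O)c2c1O[C@H](c1ccc(O)c(O)c1)[C@H](O)[C@H]2c1c(O)cc(O)c2c1O[C@H](c1ccc(O)c(O)c1)[C@H](O)[C@H]2c1c(O)cc(O)c2c1O[C@H](c1ccc(O)c(O)c1)[C@H](O)C2 | target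

**Step count and risks**
Total step count: 14. Longest linear sequence: 8 steps (steps 1–5, then 12, 13, 14).

Steps most likely to fail:

1. Step 11 (proposed new method). The first C–C bond formation may show poor facial or endo/exo selectivity, the oxocarbenium ion may alkylate a phloroglucinol-type ring of another molecule instead of the enol ether, or the C4 ether of the product may ionise early. Fallback with known chemistry, giving up the de novo ring construction: it sets out from electrophile 4 and trimer 8, which are coupled with catalytic AgBF4 in CH2Cl2 as in step 5 to give the tri-O-acetyl hexadeca-O-benzyl tetramer F1, and methanolysis of its three acetates with NaOMe in MeOH/THF brings the route back at compound 26.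

2. Step 12. The electrophile may self-condense through its own free C8 or react at a C6 position, and long exposure to the Lewis acid may scramble interflavan bonds. Fallback that caps the nucleophilic site: it sets out from 23, which is brominated with NBS in CH2Cl2 at −40 °C at C8 to give the 8-bromo electrophile F2; TMSOTf coupling with 8 gives the 8-bromo protected tetramer F3; NaOMe methanolysis gives the 8-bromo hexadeca-O-benzyl tetramer F4; hydrogenolysis over Pd(OH)2/C with H2 and Et3N removes the benzyl groups and the bromine together and comes back at compound 27.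

3. Step 10. The α-chloro ether may C-alkylate the very electron-rich phenol ring instead of oxygen, and the mixed acetal may be lost by hydrolysis on isolation. Fallback through C–H oxidation in place of O-alkylation of an oxocarbenium precursor: it sets out from phenol 18, which is etherified with 3,4-bis(benzyloxy)benzyl chloride (ClCc1ccc(OCc2ccccc2)c(OCc2ccccc2)c1; K2CO3, DMF, rt) to give the benzyl aryl ether F5; DDQ in CH2Cl2/MeOH at 0 °C oxidises the dialkoxybenzylic CH2 selectively, and methanol captures the cation to come back at compound 20.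

Further compounds
F1 | step 11 | [3-O-acetyl-tetra-O-benzylepicatechin]-(4β→8)-[3-O-acetyl-tetra-O-benzylepicatechin]-(4β→8)-[3-O-acetyl-tetra-O-benzylepicatechin]-(4β→8)-[tetra-O-benzylepicatechin] | c3ccccc3COc1cc(OCc3ccccc3)c2c(c1)O[C@H](c1ccc(OCc3ccccc3)c(OCc3ccccc3)c1)[C@H](OC(C)=O)[C@H]2c1c(OCc3ccccc3)cc(OCc3ccccc3)c2c1O[C@H](c1ccc(OCc3ccccc3)c(OCc3ccccc3)c1)[C@H](OC(C)=O)[C@H]2c1c(OCc3ccccc3)cc(OCc3ccccc3)c2c1O[C@H](c1ccc(OCc3ccccc3)c(OCc3ccccc3)c1)[C@H](OC(C)=O)[C@H]2c1c(OCc3ccccc3)cc(OCc3ccccc3)c2c1O[C@H](c1ccc(OCc3ccccc3)c(OCc3ccccc3)c1)[C@H](O)C2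
F2 | step 12 | (2R,3R,4R)-5,7-bis(benzyloxy)-2-[3,4-bis(benzyloxy)phenyl]-8-bromo-4-{[(1S,2R)-2-phenylcyclohexyl]oxy}chroman-3-yl benzoate | c3ccccc3COc1cc(OCc3ccccc3)c2c(c1Br)O[C@H](c1ccc(OCc3ccccc3)c(OCc3ccccc3)c1)[C@H](OC(=O)c1ccccc1)[C@@H]2O[C@H]1CCCC[C@@H]1c1ccccc1
F3 | step 12 | [3-O-benzoyl-8-bromo-tetra-O-benzylepicatechin]-(4β→8)-[3-O-acetyl-tetra-O-benzylepicatechin]-(4β→8)-[3-O-acetyl-tetra-O-benzylepicatechin]-(4β→8)-[tetra-O-benzylepicatechin] | c3ccccc3COc1cc(OCc3ccccc3)c2c(c1Br)O[C@H](c1ccc(OCc3ccccc3)c(OCc3ccccc3)c1)[C@H](OC(=O)c1ccccc1)[C@H]2c1c(OCc3ccccc3)cc(OCc3ccccc3)c2c1O[C@H](c1ccc(OCc3ccccc3)c(OCc3ccccc3)c1)[C@H](OC(C)=O)[C@H]2c1c(OCc3ccccc3)cc(OCc3ccccc3)c2c1O[C@H](c1ccc(OCc3ccccc3)c(OCc3ccccc3)c1)[C@H](OC(C)=O)[C@H]2c1c(OCc3ccccc3)cc(OCc3ccccc3)c2c1O[C@H](c1ccc(OCc3ccccc3)c(OCc3ccccc3)c1)[C@H](O)C2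
F4 | step 12 | 8-bromo-hexadeca-O-benzyl epicatechin-(4β→8) tetramer (bromine at C8 of the top unit) | c3ccccc3COc1cc(OCc3ccccc3)c2c(c1Br)O[C@H](c1ccc(OCc3ccccc3)c(OCc3ccccc3)c1)[C@H](O)[C@H]2c1c(OCc3ccccc3)cc(OCc3ccccc3)c2c1O[C@H](c1ccc(OCc3ccccc3)c(OCc3ccccc3)c1)[C@H](O)[C@H]2c1c(OCc3ccccc3)cc(OCc3ccccc3)c2c1O[C@H](c1ccc(OCc3ccccc3)c(OCc3ccccc3)c1)[C@H](O)[C@H]2c1c(OCc3ccccc3)cc(OCc3ccccc3)c2c1O[C@H](c1ccc(OCc3ccccc3)c(OCc3ccccc3)c1)[C@H](O)C2
F5 | step 10 | 1,3-bis(benzyloxy)-5-{[3,4-bis(benzyloxy)phenyl]methoxy}benzene | C(Oc1cc(OCc2ccccc2)cc(OCc2ccccc2)c1)c1ccc(OCc2ccccc2)c(OCc2ccccc2)c1
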